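## Analysis of the target

The target is a 4-alkoxy-5-methylcoumarin. Benzene ring A and pyranone ring B (O1, C2, C3, C4, C4a, C8a) carry a methyl group at C5 and, on O4, an oxidised geranyl chain, numbered here C1′ to C8′ from the ether oxygen. The chain holds a (2′E) trisubstituted alkene, a (5′E) disubstituted alkene and, between them, the only stereocentre, the doubly allylic carbinol C4′ (R). C7′ is a tertiary allylic hydroperoxide, so the hydroxyl group on C4′ and the hydroperoxy group on C7′ stand 1,4 to each other across C5′=C6′. This O–C4′–C5′=C6′–C7′–OO unit is the feature the plan rests on: it is what a 1,4-opening of a C4′,C5′-epoxide next to a C6′=C7′ alkene would leave behind. With one stereocentre there is no relative configuration to set, but C4′ must be made as one enantiomer at a position that ionises easily to a pentadienyl cation. The sensitive groups are the O–O bond (reducing agents, phosphines, low-valent metals, strong acid), the doubly allylic alcohol (acid, oxidants) and the O4–C1′ bond, a vinylogous allyl ester that can ionise or undergo Claisen rearrangement to C3 on heating. The hard part is to put the hydroperoxide on C7′ alone, with the (E) alkene and with no reduction after it, beside two other alkenes (C2′=C3′ and C3=C4), while controlling C4′.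

## Retrosynthetic reasoning

**15 ⇒ 14 + 10.** The C7′–O bond is cut, the alkene is moved back from C5′=C6′ to C6′=C7′ and the C4′ oxygen is tied to C5′. This gives the divinyl epoxide 14 and hydrogen peroxide 10. The cut is made here because the forward reaction makes the hydroperoxide, the (E) alkene and the free C4′ carbinol in one operation, as the last step, so the O–O bond meets no other reagent. C4′ is stored in 14 as an epoxide carbon, which needs no protecting group, and the configuration at C5′ is lost in the reaction and so need not be controlled. The forward reaction has to ionise only the C5′–O bond, deliver 10 to C7′ and not to C5′, and give the (E) alkene.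

**14 ⇒ 11 + 13.** The C6′=C7′ bond is cut to the epoxy aldehyde 11 and the ylide 13, which is made from the phosphonium salt 12. Both alkene substituents on C7′ are methyl, so no geometry is at stake.

**11 ⇒ 9 + 10.** Both C–O bonds of the oxirane are cut to the dienal 9 and 10. An amine-catalysed nucleophilic epoxidation is chosen because it acts only on the alkene conjugated to the aldehyde (C4′=C5′) and leaves C2′=C3′ and the coumarin alone. It sets C4′, the β-carbon, under catalyst control.

**9 ⇒ 7 + 8.** The C4′=C5′ bond is cut to the enal 7 and the two-carbon formyl ylide 8.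

**7 ⇒ 5.** The aldehyde oxygen on C4′ is removed, which leads to the prenyl ether 5. The forward reaction is an allylic C–H oxidation of the (E)-methyl group and passes through the alcohol 6.

**5 ⇒ 3 + 4.** The O4–C1′ bond is cut to 4-hydroxy-5-methylcoumarin 3 and prenol 4. The forward reaction must alkylate O4 and not C3 or O2.

**3 ⇒ 1 + 2.** Ring B is opened at C2–C3 and O1–C2 to the acetophenone 1 and diethyl carbonate 2.

## Alternatives that were turned down

**Alternative 1:** The textbook disconnection cuts C7′–O and returns the alkene to C6′=C7′. The forward key step is a Schenck ene reaction of singlet oxygen with the (4′R)-4′-hydroxygeranyl ether A1, which would come from 7 by asymmetric allylation and cross-metathesis. It was turned down for three reasons: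
- The perepoxide on a 2-methylalk-2-ene takes hydrogen almost equally from C5′ and from the cis methyl group on C7′. The branched, oxygen-bearing C4′ next to C5′ should tilt this further toward the methyl group.
- The wanted tertiary hydroperoxide would therefore be about half of the product at best and would have to be separated from an isomeric hydroperoxide at the last step. The C2′=C3′ alkene of A1, an allylic alcohol, is a second ene site.
- A1 costs as many steps as 14, so nothing is gained and half of the material is lost at the end.

**Alternative 2:** This cuts C5′=C6′. The forward key step is a cross-metathesis of the (R)-divinyl carbinol A2 with the hydroperoxide A3 or a protected form of it. It was turned down for these reasons: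
- Ruthenium alkylidenes and their phosphine ligands are oxidised by hydroperoxides. A3 would need a peroxide protecting group, and its acid removal threatens the doubly allylic alcohol.
- The alkene of A3 sits next to a fully substituted carbon and is a slow partner. A2 can homodimerise, and ruthenium hydrides can isomerise its carbinol to an enone.
- A2 needs an enantioselective vinyl addition to the α-branched enal 7, which is less well precedented than the steps used here.
- The step count is the same, and the stereocentre and the peroxide are made separately instead of being tied together.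

**Alternative 3:** This cuts C4′–C5′. The forward key step is a catalytic asymmetric addition to 7 of an alkenyl metal made from the (E)-vinyl iodide A4, to give the protected target A5. It was turned down for these reasons:
- The metals that make this bond (divalent chromium, organozinc reagents, zirconium hydrides on the way to the alkenyl metal) cleave O–O bonds, so even a peroxyketal is at risk.
- A4 needs three or more steps of its own, and the last step would be an acid deprotection next to the doubly allylic alcohol.
- If the peroxide is left out of the fragment, the problem falls back to Alternative 1.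

Key step: step 7

Remark: the sense of induction in step 5 is taken from the face-shielding model of (E)-iminium ions of diarylprolinol silyl ethers; if the opposite sense were found, the antipodal catalyst would be used and nothing else would change.

## Route

Step 1
Reactants: 1 1-(2-hydroxy-6-methylphenyl)ethan-1-one; 2 diethyl carbonate
Product: 3 4-hydroxy-5-methyl-2H-chromen-2-one
Conditions: NaH (3.5 equiv), toluene, 110 °C; then aq. HCl
Reagents that add atoms: none
Why: Claisen-type C-acylation of the ketone enolate by 2 and lactonisation of the phenoxide onto the resulting β-keto ester, the standard 4-hydroxycoumarin synthesis from 2-hydroxyacetophenones. The methyl group ortho to the acetyl group ends up at C5.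

Step 2
Reactants: 3 4-hydroxy-5-methyl-2H-chromen-2-one; 4 3-methylbut-2-en-1-ol
Product: 5 5-methyl-4-[(3-methylbut-2-en-1-yl)oxy]-2H-chromen-2-one
Conditions: PPh3, DIAD, THF, 0 °C to rt
Reagents that add atoms: none
Why: Mitsunobu reaction. The acidic vinylogous acid 3 should be alkylated on O4 by the oxyphosphonium salt of the primary allylic alcohol 4, which avoids the C3-alkylation seen with base and prenyl halides.

Step 3
Reactants: 5 5-methyl-4-[(3-methylbut-2-en-1-yl)oxy]-2H-chromen-2-one
Product: 7 (2E)-2-methyl-4-[(5-methyl-2-oxo-2H-chromen-4-yl)oxy]but-2-enal, via (E)-allylic alcohol 6 (not isolated)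
Conditions: SeO2 (1.3 equiv), 1,4-dioxane/H2O (30:1), 75 °C
Reagents that add atoms: selenium dioxide, O=[Se]=O
Why: Allylic oxidation with SeO2 (ene reaction, then [2,3]-sigmatropic shift) attacks the (E)-methyl group of a trisubstituted alkene selectively, and more than one equivalent carries the alcohol 6 on to the (E)-enal. The temperature stays well below that needed for Claisen rearrangement of the coumarinyl allyl ether.

Step 4
Reactants: 7 (2E)-2-methyl-4-[(5-methyl-2-oxo-2H-chromen-4-yl)oxy]but-2-enal; 8 (triphenylphosphoranylidene)acetaldehyde
Product: 9 (2E,4E)-4-methyl-6-[(5-methyl-2-oxo-2H-chromen-4-yl)oxy]hexa-2,4-dienal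
Conditions: 8 (1.2 equiv), toluene, 80 °C
Reagents that add atoms: none
Why: Wittig reaction with the stabilised formyl ylide 8 should form C4′=C5′ with (E) geometry under neutral conditions. Only a slight excess is used because the product is also an aldehyde.

Step 5
Reactants: 9 (2E,4E)-4-methyl-6-[(5-methyl-2-oxo-2H-chromen-4-yl)oxy]hexa-2,4-dienal; 10 hydrogen peroxide
Product: 11 (2R,3S)-3-{(2E)-4-[(5-methyl-2-oxo-2H-chromen-4-yl)oxy]but-2-en-2-yl}oxirane-2-carbaldehyde
Conditions: (R)-2-{bis[3,5-bis(trifluoromethyl)phenyl][(trimethylsilyl)oxy]methyl}pyrrolidine (10 mol%), 35% aq. 10 (1.3 equiv), CH2Cl2, rt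
Reagents that add atoms: none
Why: Iminium-catalysed Weitz–Scheffer-type epoxidation. 10 adds to C4′, the β-carbon of the (E)-iminium ion, from the face left open by the aryl(silyloxy)methyl arm of the (R)-catalyst, which should set C4′ as drawn, and the enamine then closes the trans oxirane. Only the alkene conjugated to the aldehyde is activated, and the configuration at C5′ need not be clean because that centre disappears in step 7.

Step 6
Reactants: 11 (2R,3S)-3-{(2E)-4-[(5-methyl-2-oxo-2H-chromen-4-yl)oxy]but-2-en-2-yl}oxirane-2-carbaldehyde; 12 isopropyltriphenylphosphonium iodide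
Product: 14 5-methyl-4-({(2E)-3-[(2S,3S)-3-(2-methylprop-1-en-1-yl)oxiran-2-yl]but-2-en-1-yl}oxy)-2H-chromen-2-one, via isopropylidenetriphenylphosphorane 13 (not isolated)
Conditions: KN(SiMe3)2, THF, 0 °C; then 11, −78 °C to 0 °C
Reagents that add atoms: none
Why: Wittig reaction of the non-stabilised ylide 13 with a 2,3-epoxy aldehyde at low temperature, a routine olefination for this substrate class. No alkene geometry arises (two methyl groups) and C4′ is not touched.

Step 7
Reactants: 14 5-methyl-4-({(2E)-3-[(2S,3S)-3-(2-methylprop-1-en-1-yl)oxiran-2-yl]but-2-en-1-yl}oxy)-2H-chromen-2-one; 10 hydrogen peroxide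
Product: 15 4-{[(2E,4R,5E)-7-hydroperoxy-4-hydroxy-3,7-dimethylocta-2,5-dien-1-yl]oxy}-5-methyl-2H-chromen-2-one
Conditions: 10 (10 equiv, solution in Et2O dried over MgSO4), H3PMo12O40 (2 mol%), Et2O, −20 °C to 0 °C; then NaHCO3
Reagents that add atoms: none
Why: Proposed new method: acid activation of the oxirane oxygen should ionise the C5′–O bond, which is allylic to the 2-methylprop-1-enyl group, to a 1,1-dimethylallyl cation (C5′–C6′–C7′), and hydrogen peroxide in large excess should capture the tertiary terminus C7′ (SN1′ perhydrolysis); the closest known reaction types are the H3PMo12O40-catalysed 1,2-perhydrolysis of epoxides at the more substituted carbon and the acid-catalysed 1,4-solvolysis of vinyl epoxides by alcohols. No ring is closed. No new stereocentre is formed: C4′ keeps its configuration because the C4′–O bond is never broken, and C5′ becomes trigonal, so 14 and any C5′ epimer of it give the same product. Capture at C7′ and not at C5′ is secured by the larger positive charge on the dialkylated terminus and by the hindered, inductively deactivated C5′ next to the coordinated C4′ oxygen. The (E) geometry of C5′=C6′ is secured by allylic 1,3-strain, since a (Z) cation would press C4′ against the inside methyl group on C7′, and the (E) cation cannot be trapped by the C4′ oxygen to a dihydrofuran. Ionisation of the C4′–O bond is disfavoured because that allyl cation would have only secondary termini, one next to the electron-poor CH2OAr group. Low temperature and a short contact time are needed so that the doubly allylic alcohol of 15 and the coumarinyl allyl ether are not ionised in turn.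

## Compound list

1 | 1-(2-hydroxy-6-methylphenyl)ethan-1-one | CC(=O)c1c(C)cccc1O | starting material
2 | diethyl carbonate | CCOC(=O)OCC | starting material
3 | 4-hydroxy-5-methyl-2H-chromen-2-one | Cc1cccc2oc(=O)cc(O)c12 | intermediate
4 | 3-methylbut-2-en-1-ol | CC(C)=CCO | starting material
5 | 5-methyl-4-[(3-methylbut-2-en-1-yl)oxy]-2H-chromen-2-one | CC(C)=CCOc1cc(=O)oc2cccc(C)c12 | intermediate
6 | 4-{[(2E)-4-hydroxy-3-methylbut-2-en-1-yl]oxy}-5-methyl-2H-chromen-2-one | C/C(=C\COc1cc(=O)oc2cccc(C)c12)CO | intermediate
7 | (2E)-2-methyl-4-[(5-methyl-2-oxo-2H-chromen-4-yl)oxy]but-2-enal | C/C(=C\COc1cc(=O)oc2cccc(C)c12)C=O | intermediate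
8 | (triphenylphosphoranylidene)acetaldehyde | O=CC=P(c1ccccc1)(c1ccccc1)c1ccccc1 | starting material
9 | (2E,4E)-4-methyl-6-[(5-methyl-2-oxo-2H-chromen-4-yl)oxy]hexa-2,4-dienal | C/C(=C\COc1cc(=O)oc2cccc(C)c12)/C=C/C=O | intermediate
10 | hydrogen peroxide | OO | starting material
11 | (2R,3S)-3-{(2E)-4-[(5-methyl-2-oxo-2H-chromen-4-yl)oxy]but-2-en-2-yl}oxirane-2-carbaldehyde | C/C(=C\COc1cc(=O)oc2cccc(C)c12)[C@@H]3O[C@H]3C=O | intermediate
12 | isopropyltriphenylphosphonium iodide | CC(C)[P+](c1ccccc1)(c1ccccc1)c1ccccc1.[I-] | starting material
13 | isopropylidenetriphenylphosphorane | CC(C)=P(c1ccccc1)(c1ccccc1)c1ccccc1 | intermediate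
14 | 5-methyl-4-({(2E)-3-[(2S,3S)-3-(2-methylprop-1-en-1-yl)oxiran-2-yl]but-2-en-1-yl}oxy)-2H-chromen-2-one | C/C(=C\COc1cc(=O)oc2cccc(C)c12)[C@@H]3O[C@H]3C=C(C)C | intermediate
15 | 4-{[(2E,4R,5E)-7-hydroperoxy-4-hydroxy-3,7-dimethylocta-2,5-dien-1-yl]oxy}-5-methyl-2H-chromen-2-one | C/C(=C\COc1cc(=O)oc2cccc(C)c12)[C@H](O)/C=C/C(C)(C)OO | target

## Step count and least certain steps

Total step count: 7. Longest linear sequence: 7 (1 → 3 → 5 → 7 → 9 → 11 → 14 → 15).

**Step 7 (key step, proposed new method).**
- Risk: the allyl cation may be captured at C5′ instead of C7′ (1,2-perhydrolysis), may lose a methyl proton to a 1,3-diene, or a hydride may shift from C4′ to give a β,γ-unsaturated ketone. After the product forms, the acid may ionise its doubly allylic alcohol, or a molybdenum peroxo species may epoxidise it. All of these come from using an acid and a peroxide together on a substrate that ionises easily.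
- Fallback, known chemistry only: it sets out from 7 and comes back to the route at 15. Brown allylation of 7 with the B-allyldiisopinocampheylborane made from (+)-B-methoxydiisopinocampheylborane and allylmagnesium bromide (Et2O, −78 °C, ethanolamine work-up) should give the (4′R)-homoallylic alcohol F1. Cross-metathesis of F1 with excess 2-methylbut-2-ene and second-generation Grubbs catalyst should give the (4′R)-4′-hydroxygeranyl ether F2, the same compound as A1. Schenck ene reaction of F2 (O2, tetraphenylporphyrin, visible light, CH2Cl2, 0 °C) should give 15 together with the regioisomeric secondary hydroperoxide, which would be removed by chromatography.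

**Step 5.**
- Risk: 10 may add at the far end of the dienyl iminium ion (1,6-addition); the dienal may scramble its geometry through a trienamine; the acid-labile vinyl epoxy aldehyde may decompose on work-up; the facial preference may be weak or reversed.
- Fallback: it sets out from 9 and comes back at 11. Luche reduction of 9 (NaBH4, CeCl3·7H2O, MeOH, 0 °C) should give the dienol F3. Sharpless asymmetric epoxidation of F3 (Ti(OiPr)4, L-(+)-diisopropyl tartrate, t-BuOOH, 4 Å molecular sieves, CH2Cl2, −20 °C) should epoxidise only the allylic-alcohol alkene and give the (2S,3S)-epoxy alcohol F4 with a well-established sense of induction. Dess–Martin periodinane with NaHCO3 in CH2Cl2 should then give 11.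

**Step 4.**
- Risk: the product dienal is less hindered than 7 and may be olefinated a second time; slow conversion of the α-branched enal leaves time for thermal Claisen rearrangement of the coumarinyl allyl ether.
- Fallback: it sets out from 7 and comes back at 9. Wittig reaction of 7 with the ylide from (1,3-dioxolan-2-ylmethyl)triphenylphosphonium bromide and KOtBu (THF, 0 °C) should give the dienyl dioxolane F5, whose masked aldehyde cannot react again. Hydrolysis with dilute aqueous HCl in THF should release 9 and equilibrate any (Z) isomer to the (E) enal.

**Step 2.**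
- Risk: alkylation at O2 (giving a 2-alkoxychromone) or at C3 instead of O4, helped by the peri methyl group at C5 that hinders O4.
- Fallback: it sets out from 3 and comes back at 5, with the polarity reversed. POCl3 should convert 3 into 4-chloro-5-methyl-2H-chromen-2-one F6. The sodium alkoxide of 4 (NaH, THF, 0 °C) should then displace chloride at C4 by addition–elimination to give 5.

## Further compounds

F1 | step 7 | 4-{[(2E,4R)-4-hydroxy-3-methylhepta-2,6-dien-1-yl]oxy}-5-methyl-2H-chromen-2-one | C/C(=C\COc1cc(=O)oc2cccc(C)c12)[C@H](O)CC=C
F2 | step 7 | 4-{[(2E,4R)-4-hydroxy-3,7-dimethylocta-2,6-dien-1-yl]oxy}-5-methyl-2H-chromen-2-one | C/C(=C\COc1cc(=O)oc2cccc(C)c12)[C@H](O)CC=C(C)C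
F3 | step 5 | 4-{[(2E,4E)-6-hydroxy-3-methylhexa-2,4-dien-1-yl]oxy}-5-methyl-2H-chromen-2-one | C/C(=C\COc1cc(=O)oc2cccc(C)c12)/C=C/CO
F4 | step 5 | 4-({(2E)-3-[(2S,3S)-3-(hydroxymethyl)oxiran-2-yl]but-2-en-1-yl}oxy)-5-methyl-2H-chromen-2-one | C/C(=C\COc1cc(=O)oc2cccc(C)c12)[C@@H]3O[C@H]3CO
F5 | step 4 | 4-{[(2E,4E)-5-(1,3-dioxolan-2-yl)-3-methylpenta-2,4-dien-1-yl]oxy}-5-methyl-2H-chromen-2-one | C/C(=C\COc1cc(=O)oc2cccc(C)c12)/C=C/C3OCCO3
F6 | step 2 | 4-chloro-5-methyl-2H-chromen-2-one | Cc1cccc2oc(=O)cc(Cl)c12
A1 | alternative 1 | 4-{[(2E,4R)-4-hydroxy-3,7-dimethylocta-2,6-dien-1-yl]oxy}-5-methyl-2H-chromen-2-one | C/C(=C\COc1cc(=O)oc2cccc(C)c12)[C@H](O)CC=C(C)C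
A2 | alternative 2 | 4-{[(2E,4R)-4-hydroxy-3-methylhexa-2,5-dien-1-yl]oxy}-5-methyl-2H-chromen-2-one | C/C(=C\COc1cc(=O)oc2cccc(C)c12)[C@H](O)C=C
A3 | alternative 2 | 2-methylbut-3-en-2-yl hydroperoxide | C=CC(C)(C)OO
A4 | alternative 3 | (1E)-1-iodo-3-[(2-methoxypropan-2-yl)peroxy]-3-methylbut-1-ene | I/C=C/C(C)(C)OOC(C)(C)OC
A5 | alternative 3 | 4-({(2E,4R,5E)-4-hydroxy-7-[(2-methoxypropan-2-yl)peroxy]-3,7-dimethylocta-2,5-dien-1-yl}oxy)-5-methyl-2H-chromen-2-one | C/C(=C\COc1cc(=O)oc2cccc(C)c12)[C@H](O)/C=C/C(C)(C)OOC(C)(C)OC
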